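**Plan**

- Locants: ring A is the benzoyl ring (C1 carbonyl-bearing, C2 and C4 OMe, C3 CH2OH, C6 CH3). Ring B is the salicylic acid ring (C1' CO2H, C2' OH, C3' CH3, C4' O-acyl, C5' H, C6' CH3).
- Retrosynthesis: cut the depside ester bond O(C4')–C(=O); take the C1' carboxyl back to a formyl group and cut C1'–CHO; open ring B at C2'–C3' and C4'–C5' into 3-methylcyclobut-2-en-1-one and 1-(triisopropylsilyloxy)propyne; cut ring A at C1–CO2H and C3–CH2OH back to 3,5-dimethoxytoluene.
- Enabling feature: ring B without its C1' carboxyl is the symmetric 2,5-dimethylresorcinol. The benzannulation builds it with the C2' oxygen as a free phenol (from the ketene carbonyl) and the C4' oxygen as a silyl ether (from the ynol ether), so formylation happens once, at C1', and the ring A acyl group later goes to O4'.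
- Forward order: ring B closes in step 4, then C1' formylation and desilylation. Ring A acid is made in four steps from 3,5-dimethoxytoluene and joined at O4'. Chlorite oxidation and a last desilylation finish the route.
- Stereochemistry: the target has no stereocentre, so nothing has to be controlled.

Key step: step 4

Remark: the C2' hydroxyl is left unprotected from step 5 on, on the assumption that its hydrogen bond to the C1' carbonyl and its two ortho neighbours keep it from being acylated; the volatile 3-methylcyclobut-2-en-1-one is carried as a titrated solution.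

**Route**

Step 1
Reactants: 1 propyne; 2 trichloroacetyl chloride
Product: 4 4,4-dichloro-3-methylcyclobut-2-en-1-one, via dichloroketene 3 (not isolated)
Conditions: Zn–Cu couple, 1 (excess, dry-ice condenser), slow addition of 2, Et2O/DME, 0 °C → rt
Reagents that add atoms: none
Why: Zinc reduces 2 to dichloroketene, which adds to the alkyne in a thermal [2+2] ketene–alkyne cycloaddition with the ketene carbonyl carbon bonding to the unsubstituted alkyne terminus, the standard entry to 3-alkyl-4,4-dichlorocyclobutenones.

Step 2
Reactants: 4 4,4-dichloro-3-methylcyclobut-2-en-1-one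
Product: 5 3-methylcyclobut-2-en-1-one
Conditions: Zn dust, AcOH, TMEDA, EtOH, 0 °C → rt
Reagents that add atoms: none
Why: Zinc in acetic acid buffered by TMEDA removes both α-chlorines by reductive dehalogenation without reducing or isomerising the strained enone, and the volatile product is kept cold and handled as a solution.

Step 3
Reactants: 1 propyne; 6 triisopropylsilyl trifluoromethanesulfonate
Product: 9 1-(triisopropylsilyloxy)propyne, via prop-1-ynyllithium 7 (not isolated), via lithium prop-1-yn-1-olate 8 (not isolated)
Conditions: 1, n-BuLi, THF, −78 °C; LiOOt-Bu (from t-BuOOH and LiN(SiMe3)2), THF, −78 → 0 °C; then 6, −78 → 0 °C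
Reagents that add atoms: lithium tert-butyl peroxide, made in the flask from tert-butyl hydroperoxide, CC(C)(C)OO
Why: Lithium tert-butyl peroxide transfers an oxygen atom to the acetylide carbon (electrophilic oxygenation of a lithium acetylide to a lithium ynolate), and the bulky silyl triflate then silylates the ynolate on oxygen, not on carbon, giving the ynol silyl ether.

Step 4
Reactants: 5 3-methylcyclobut-2-en-1-one; 9 1-(triisopropylsilyloxy)propyne
Product: 14 2,5-dimethyl-3-(triisopropylsilyloxy)phenol, via vinylketene 10 (not isolated), via vinylcyclobutenone 11 (not isolated), via dienylketene 12 (not isolated), via cyclohexadienone 13 (not isolated)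
Conditions: 5 (1.0 equiv), 9 (1.2 equiv), PhMe (0.5 M), sealed tube, 80 °C then 110 °C
Reagents that add atoms: none
Why: On heating, 5 opens by 4π-electrocyclic cleavage of its C1–C4 bond to vinylketene 10, whose ketene C=C adds to the ynol ether in a [2+2] cycloaddition to give 11; 4π opening of 11 to dienylketene 12, 6π-electrocyclisation to 13 and enolisation then give phenol 14. The closest known reaction type is the Danheiser benzannulation of cyclobutenones with trialkylsilyloxyalkynes, which gives resorcinol monosilyl ethers. Ring B is closed by the thermal disrotatory 6π-electrocyclisation, which re-forms the C1'–C2' bond after the [2+2] event has made the C2'–C3' and C4'–C5' bonds. No stereocentre is created, because the single sp3 stereocentre of 11 is lost again on ring opening. The step needs one orientation in the [2+2] addition, and the polarisation of the ynol ether secures it: the electron-rich methyl-bearing carbon bonds to the electrophilic ketene carbonyl carbon, so the ketene oxygen becomes the free C2' hydroxyl next to the C3' methyl and the silyloxy group ends up at C4'. A slight excess of 9 at moderate concentration keeps 10 from dimerising or from acylating the phenol already formed.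

Step 5
Reactants: 14 2,5-dimethyl-3-(triisopropylsilyloxy)phenol
Product: 16 2-hydroxy-3,6-dimethyl-4-(triisopropylsilyloxy)benzaldehyde, via salicyl alcohol magnesium salt 15 (not isolated)
Conditions: MgCl2, Et3N, (CH2O)n, MeCN, reflux; then 1 M HCl
Reagents that add atoms: paraformaldehyde (formaldehyde unit), C=O
Why: In this magnesium-mediated ortho-formylation (Casnati–Skattebøl reaction) the magnesium phenoxide of 14 delivers formaldehyde through a six-membered chelate to C1', the only free carbon ortho to the free hydroxyl, and a second formaldehyde oxidises the magnesium-bound salicyl alcohol 15 by hydride transfer, while the silylated C4' oxygen cannot direct a second formylation to C5'.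

Step 6
Reactants: 16 2-hydroxy-3,6-dimethyl-4-(triisopropylsilyloxy)benzaldehyde
Product: 17 2,4-dihydroxy-3,6-dimethylbenzaldehyde
Conditions: n-Bu4NF, THF, 0 °C; then 1 M HCl
Reagents that add atoms: none
Why: Fluoride cleaves the aryl silicon–oxygen bond (fluoride-mediated desilylation), driven by the strong Si–F bond and the good phenoxide leaving group para to the formyl group, and neither the aldehyde nor the ring is touched.

Step 7
Reactants: 18 3,5-dimethoxytoluene
Product: 20 (2,6-dimethoxy-4-methylphenyl)methanol, via aryllithium 19 (not isolated)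
Conditions: n-BuLi, TMEDA, THF, 0 °C; (CH2O)n, 0 °C → rt; H2O
Reagents that add atoms: paraformaldehyde (formaldehyde unit), C=O
Why: Directed ortho-metalation places lithium on the ring carbon flanked by both methoxy groups, which becomes C3 of ring A, and the aryllithium adds to formaldehyde to give the benzylic alcohol.

Step 8
Reactants: 20 (2,6-dimethoxy-4-methylphenyl)methanol
Product: 21 tert-butyl[(2,6-dimethoxy-4-methylphenyl)methoxy]dimethylsilane
Conditions: TBSCl, imidazole, DMF, rt
Reagents that add atoms: tert-butyldimethylsilyl chloride, CC(C)(C)[Si](C)(C)Cl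
Why: Standard silylation of a primary alcohol with TBSCl and imidazole protects the hydroxymethyl group against the organolithium of step 10 and the acylation of step 11.

Step 9
Reactants: 21 tert-butyl[(2,6-dimethoxy-4-methylphenyl)methoxy]dimethylsilane
Product: 22 [(3-bromo-2,6-dimethoxy-4-methylphenyl)methoxy](tert-butyl)dimethylsilane
Conditions: NBS, MeCN, 0 °C, dark
Reagents that add atoms: N-bromosuccinimide, O=C1CCC(=O)N1Br
Why: Electrophilic aromatic bromination by NBS in a polar solvent attacks one of the two symmetry-equivalent free ring positions, each ortho to one methoxy group and para to the other, so a single monobromide is expected.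

Step 10
Reactants: 22 [(3-bromo-2,6-dimethoxy-4-methylphenyl)methoxy](tert-butyl)dimethylsilane
Product: 24 3-{[(tert-butyldimethylsilyl)oxy]methyl}-2,4-dimethoxy-6-methylbenzoic acid, via aryllithium 23 (not isolated)
Conditions: n-BuLi, THF, −78 °C; CO2 (g), −78 °C → rt; then dil. HCl to pH 4, 0 °C
Reagents that add atoms: carbon dioxide, O=C=O
Why: Bromine–lithium exchange at −78 °C is faster than any deprotonation, and the resulting aryllithium is carboxylated by CO2 (carboxylation of an organolithium), which installs the C1 carboxyl between the C2 methoxy and C6 methyl groups.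

Step 11
Reactants: 24 3-{[(tert-butyldimethylsilyl)oxy]methyl}-2,4-dimethoxy-6-methylbenzoic acid; 17 2,4-dihydroxy-3,6-dimethylbenzaldehyde
Product: 26 4-formyl-3-hydroxy-2,5-dimethylphenyl 3-{[(tert-butyldimethylsilyl)oxy]methyl}-2,4-dimethoxy-6-methylbenzoate, via acid chloride 25 (not isolated)
Conditions: 24, 1-chloro-N,N,2-trimethylprop-1-en-1-amine, CH2Cl2, 0 °C → rt; then 17, Et3N, DMAP (cat.), CH2Cl2, 0 °C → rt
Reagents that add atoms: none
Why: The Ghosez reagent converts the hindered acid into its acid chloride without releasing acid, and DMAP-catalysed O-acylation (nucleophilic acyl-transfer catalysis) then takes place at the C4' hydroxyl, the more acidic and less hindered one, because the C2' hydroxyl is hydrogen-bonded to the formyl group and flanked by two substituents.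

Step 12
Reactants: 26 4-formyl-3-hydroxy-2,5-dimethylphenyl 3-{[(tert-butyldimethylsilyl)oxy]methyl}-2,4-dimethoxy-6-methylbenzoate
Product: 27 4-[(3-{[(tert-butyldimethylsilyl)oxy]methyl}-2,4-dimethoxy-6-methylbenzoyl)oxy]-2-hydroxy-3,6-dimethylbenzoic acid
Conditions: NaClO2, NaH2PO4, 2-methylbut-2-ene, t-BuOH/THF/H2O, 0 °C → rt
Reagents that add atoms: sodium chlorite, [Na+].[O-]Cl=O
Why: The Pinnick oxidation converts the aromatic aldehyde into the acid with chlorous acid while 2-methylbut-2-ene traps the hypochlorous acid by-product, and the buffer at about pH 4 should leave the silyl ether, the aryl ester and the electron-rich rings intact.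

Step 13
Reactants: 27 4-[(3-{[(tert-butyldimethylsilyl)oxy]methyl}-2,4-dimethoxy-6-methylbenzoyl)oxy]-2-hydroxy-3,6-dimethylbenzoic acid
Product: 28 2-hydroxy-4-{[3-(hydroxymethyl)-2,4-dimethoxy-6-methylbenzoyl]oxy}-3,6-dimethylbenzoic acid (CNP0372912.0)
Conditions: HF·pyridine, pyridine, THF, 0 °C → rt
Reagents that add atoms: none
Why: Fluoride-mediated desilylation with pyridine-buffered HF removes the primary silyl ether through Si–F bond formation under conditions too mild to cleave the hindered aryl ester or to ionise the benzylic alcohol.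

**Compound list**

1 | propyne | CC#C | starting material
2 | trichloroacetyl chloride | O=C(Cl)C(Cl)(Cl)Cl | starting material
3 | dichloroketene | O=C=C(Cl)Cl | intermediate
4 | 4,4-dichloro-3-methylcyclobut-2-en-1-one | CC1=CC(=O)C1(Cl)Cl | intermediate
5 | 3-methylcyclobut-2-en-1-one | CC1=CC(=O)C1 | intermediate
6 | triisopropylsilyl trifluoromethanesulfonate | CC(C)[Si](C(C)C)(C(C)C)OS(=O)(=O)C(F)(F)F | starting material
7 | prop-1-ynyllithium | [Li]C#CC | intermediate
8 | lithium prop-1-yn-1-olate | [Li+].[O-]C#CC | intermediate
9 | 1-(triisopropylsilyloxy)propyne | CC#CO[Si](C(C)C)(C(C)C)C(C)C | intermediate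
10 | 3-methylbuta-1,3-dien-1-one (vinylketene) | CC(=C)C=C=O | intermediate
11 | 2-methyl-4-(prop-1-en-2-yl)-3-(triisopropylsilyloxy)cyclobut-2-en-1-one (racemic, transient) | CC1=C(O[Si](C(C)C)(C(C)C)C(C)C)C(C(C)=C)C1=O | intermediate
12 | (3E)-2,5-dimethyl-3-(triisopropylsilyloxy)hexa-1,3,5-trien-1-one (dienylketene) | CC(=C=O)/C(O[Si](C(C)C)(C(C)C)C(C)C)=C\C(C)=C | intermediate
13 | 2,5-dimethyl-3-(triisopropylsilyloxy)cyclohexa-2,4-dien-1-one | CC1=CC(O[Si](C(C)C)(C(C)C)C(C)C)=C(C)C(=O)C1 | intermediate
14 | 2,5-dimethyl-3-(triisopropylsilyloxy)phenol | Cc1cc(O)c(C)c(O[Si](C(C)C)(C(C)C)C(C)C)c1 | intermediate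
15 | chloromagnesium 2-(hydroxymethyl)-3,6-dimethyl-5-(triisopropylsilyloxy)phenoxide | Cc1cc(O[Si](C(C)C)(C(C)C)C(C)C)c(C)c([O-])c1CO.[Mg+2].[Cl-] | intermediate
16 | 2-hydroxy-3,6-dimethyl-4-(triisopropylsilyloxy)benzaldehyde | Cc1cc(O[Si](C(C)C)(C(C)C)C(C)C)c(C)c(O)c1C=O | intermediate
17 | 2,4-dihydroxy-3,6-dimethylbenzaldehyde | Cc1cc(O)c(C)c(O)c1C=O | intermediate
18 | 3,5-dimethoxytoluene | COc1cc(C)cc(OC)c1 | starting material
19 | (2,6-dimethoxy-4-methylphenyl)lithium | [Li]c1c(OC)cc(C)cc1OC | intermediate
20 | (2,6-dimethoxy-4-methylphenyl)methanol | COc1cc(C)cc(OC)c1CO | intermediate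
21 | tert-butyl[(2,6-dimethoxy-4-methylphenyl)methoxy]dimethylsilane | COc1cc(C)cc(OC)c1CO[Si](C)(C)C(C)(C)C | intermediate
22 | [(3-bromo-2,6-dimethoxy-4-methylphenyl)methoxy](tert-butyl)dimethylsilane | COc1cc(C)c(Br)c(OC)c1CO[Si](C)(C)C(C)(C)C | intermediate
23 | (3-{[(tert-butyldimethylsilyl)oxy]methyl}-2,4-dimethoxy-6-methylphenyl)lithium | [Li]c1c(C)cc(OC)c(CO[Si](C)(C)C(C)(C)C)c1OC | intermediate
24 | 3-{[(tert-butyldimethylsilyl)oxy]methyl}-2,4-dimethoxy-6-methylbenzoic acid | COc1cc(C)c(C(=O)O)c(OC)c1CO[Si](C)(C)C(C)(C)C | intermediate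
25 | 3-{[(tert-butyldimethylsilyl)oxy]methyl}-2,4-dimethoxy-6-methylbenzoyl chloride | COc1cc(C)c(C(=O)Cl)c(OC)c1CO[Si](C)(C)C(C)(C)C | intermediate
26 | 4-formyl-3-hydroxy-2,5-dimethylphenyl 3-{[(tert-butyldimethylsilyl)oxy]methyl}-2,4-dimethoxy-6-methylbenzoate | COc1cc(C)c(C(=O)Oc2cc(C)c(C=O)c(O)c2C)c(OC)c1CO[Si](C)(C)C(C)(C)C | intermediate
27 | 4-[(3-{[(tert-butyldimethylsilyl)oxy]methyl}-2,4-dimethoxy-6-methylbenzoyl)oxy]-2-hydroxy-3,6-dimethylbenzoic acid | COc1cc(C)c(C(=O)Oc2cc(C)c(C(=O)O)c(O)c2C)c(OC)c1CO[Si](C)(C)C(C)(C)C | intermediate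
28 | 2-hydroxy-4-{[3-(hydroxymethyl)-2,4-dimethoxy-6-methylbenzoyl]oxy}-3,6-dimethylbenzoic acid | COc1cc(C)c(C(=O)Oc2cc(C)c(C(=O)O)c(O)c2C)c(OC)c1CO | target

**Step count and risks**

Total step count: 13. Longest linear sequence: 8 steps (steps 1, 2, 4, 5, 6, 11, 12, 13).

Steps most likely to fail:

1. Step 4. The volatile cyclobutenone may be lost to the headspace, and the vinylketene may be consumed by dimerisation or by acylating the phenol already formed before the ynol ether captures it. The fallback keeps the benzannulation but makes the vinylketene another way; it sets out from 9 and comes back to the route at 14. Commercial 3-methylbut-3-en-2-one (CC(=C)C(C)=O) is trifluoroacetylated (LiN(SiMe3)2, CF3CO2CH2CF3, THF, −78 °C) to 1,1,1-trifluoro-5-methylhex-5-ene-2,4-dione F1. Detrifluoroacetylative diazo transfer (MsN3, Et3N, H2O, MeCN) then gives 1-diazo-3-methylbut-3-en-2-one F2. Irradiation of F2 with 9 (CH2Cl2, rt, then PhMe, 80–110 °C) triggers a photochemical Wolff rearrangement to the same vinylketene 10 at low stationary concentration, which follows the path through 11, 12 and 13 to 14.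

2. Step 11. Acyl transfer from the doubly ortho-substituted acid chloride may be slow, so that hydrolysis, acylation at the C2' oxygen or loss of the benzylic silyl ether compete. The fallback sets out from 24 and 16 (step 6 is skipped) and comes back at 26. Acid 24 is converted with cyanuric fluoride and pyridine in CH2Cl2 into 3-{[(tert-butyldimethylsilyl)oxy]methyl}-2,4-dimethoxy-6-methylbenzoyl fluoride F3. F3 is coupled with the aryl silyl ether 16 under catalytic anhydrous fluoride (n-Bu4N[Ph3SiF2], MeCN, rt), a fluoride-catalysed acyl fluoride–silyl ether exchange. Only the oxygen that carries silicon is unmasked as a phenoxide, so the silyl group set in step 4 fixes the acylation site and the small acyl fluoride eases the steric demand.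

3. Step 12. Hypochlorous acid may escape the scavenger and chlorinate ring A at C5, or the benzylic silyl ether may be lost in the acidic buffer. The fallback sets the ring B carboxyl before ring A is attached; it sets out from 16 and comes back at 27. Chlorite oxidation of 16 (NaClO2, NaH2PO4, 2-methylbut-2-ene) gives 2-hydroxy-3,6-dimethyl-4-(triisopropylsilyloxy)benzoic acid F4. Selective carboxylate alkylation (allyl bromide, KHCO3, DMF) gives prop-2-en-1-yl 2-hydroxy-3,6-dimethyl-4-(triisopropylsilyloxy)benzoate F5. Desilylation (n-Bu4NF, THF) gives prop-2-en-1-yl 2,4-dihydroxy-3,6-dimethylbenzoate F6. Acylation with acid chloride 25 under the conditions of step 11 gives the allyl ester of the depside acid F7. Deallylation with Pd(PPh3)4 (zerovalent palladium) and morpholine in THF then gives 27 under neutral conditions.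

**Further compounds**

F1 | step 4 | 1,1,1-trifluoro-5-methylhex-5-ene-2,4-dione | CC(=C)C(=O)CC(=O)C(F)(F)F
F2 | step 4 | 1-diazo-3-methylbut-3-en-2-one | CC(=C)C(=O)C=[N+]=[N-]
F3 | step 11 | 3-{[(tert-butyldimethylsilyl)oxy]methyl}-2,4-dimethoxy-6-methylbenzoyl fluoride | COc1cc(C)c(C(=O)F)c(OC)c1CO[Si](C)(C)C(C)(C)C
F4 | step 12 | 2-hydroxy-3,6-dimethyl-4-(triisopropylsilyloxy)benzoic acid | Cc1cc(O[Si](C(C)C)(C(C)C)C(C)C)c(C)c(O)c1C(=O)O
F5 | step 12 | prop-2-en-1-yl 2-hydroxy-3,6-dimethyl-4-(triisopropylsilyloxy)benzoate | C=CCOC(=O)c1c(C)cc(O[Si](C(C)C)(C(C)C)C(C)C)c(C)c1O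
F6 | step 12 | prop-2-en-1-yl 2,4-dihydroxy-3,6-dimethylbenzoate | C=CCOC(=O)c1c(C)cc(O)c(C)c1O
F7 | step 12 | prop-2-en-1-yl 4-[(3-{[(tert-butyldimethylsilyl)oxy]methyl}-2,4-dimethoxy-6-methylbenzoyl)oxy]-2-hydroxy-3,6-dimethylbenzoate | COc1cc(C)c(C(=O)Oc2cc(C)c(C(=O)OCC=C)c(O)c2C)c(OC)c1CO[Si](C)(C)C(C)(C)C
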